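**Retrosynthetic overview**

- Target ⇐ desilylation and O-acetylation ⇐ anti (SN2) opening of a vinyl oxirane at allylic C3 by benzoic acid, which sets the 2,3-trans pair.
- Vinyl oxirane ⇐ Wharton transposition of one epoxy-ketone unit of a meso cis-bis-epoxy ketone (C4=O / C5–C6 oxirane becomes C4=C5 / C6–OH), then kinetic resolution.
- Meso bis-epoxy ketone ⇐ double nucleophilic epoxidation of an O-silylated p-quinol: both oxiranes close in one operation, anti to OSiEt3, fixing C2–O and C6–O relative to C1.
- p-Quinol ⇐ oxidative dearomatisation of 4-hydroxybenzyl benzoate ⇐ 4-hydroxybenzyl alcohol + benzoic acid.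
- Ring order: the carbocycle is the arene of the starting material; the C2–C3 and C5–C6 oxiranes form together; the C5–C6 oxirane is then consumed by the Wharton step and the C2–C3 oxirane by benzoate.

Numbering used throughout: C1 = C(OH)(CH2OBz), C2 = CH(OAc), C3 = CH(OBz), C4=C5, C6 = CH(OH), C7 = CH2OBz. The target is (1S,2S,3R,6R): the oxygens on C6, C1, C2 and C3 alternate faces (all-trans), and CH2OBz is cis to C2–O and C6–O.

Assumption: the sense of the kinetic resolution in step 6 follows the usual cation–π model for isothiourea catalysts, with the ring alkene in the place of the aryl group of 1-arylethanols. If the other enantiomer reacts faster, the (S)-catalyst is used.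

**Route**

Step 1
Reactants: 1 4-hydroxybenzyl alcohol; 2 benzoic acid
Product: 3 4-hydroxybenzyl benzoate
Conditions: PPh3, DIAD, THF, 0 °C to rt
Reagents that add atoms: none
Why: Mitsunobu esterification is chemoselective for the benzylic alcohol because the carboxylic acid, not the less acidic phenol, is the pronucleophile, and even ionisation to the p-quinone methide leads to the same ester; no stereocentre is formed.

Step 2
Reactants: 3 4-hydroxybenzyl benzoate
Product: 4 (1-hydroxy-4-oxocyclohexa-2,5-dien-1-yl)methyl benzoate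
Conditions: PhI(OAc)2, MeCN/H2O 4:1, 0 °C
Reagents that add atoms: water, O
Why: Oxidative dearomatisation of a para-substituted phenol, in which water traps the phenoxenium-type intermediate at the substituted para carbon to give the achiral p-quinol that carries the future C1 carbinol.

Step 3
Reactants: 4 (1-hydroxy-4-oxocyclohexa-2,5-dien-1-yl)methyl benzoate
Product: 5 {4-oxo-1-[(triethylsilyl)oxy]cyclohexa-2,5-dien-1-yl}methyl benzoate
Conditions: Et3SiOTf, 2,6-lutidine, CH2Cl2, −78 to 0 °C
Reagents that add atoms: triethylsilyl trifluoromethanesulfonate, CC[Si](CC)(CC)OS(=O)(=O)C(F)(F)F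
Why: Silyl triflate silylation of the hindered tertiary alcohol removes the hydrogen-bond donor that would direct the next step syn to oxygen and replaces it by a bulky group that shields that face.

Step 4
Reactants: 5 {4-oxo-1-[(triethylsilyl)oxy]cyclohexa-2,5-dien-1-yl}methyl benzoate
Product: 7 meso-{2-oxo-6-[(triethylsilyl)oxy]-4,8-dioxatricyclo[5.1.0.0^3,5]octan-6-yl}methyl benzoate (both oxirane oxygens cis to CH2OBz), via mono-epoxy enone 6 (not isolated)
Conditions: t-BuOOH (4 equiv, decane), DBU, CH2Cl2, 0 °C to rt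
Reagents that add atoms: tert-butyl hydroperoxide, CC(C)(C)OO
Why: Double Weitz–Scheffer (nucleophilic) epoxidation closes both oxirane rings in one operation, and the peroxide anion adds to each β-carbon anti to the C1–OSiEt3 bond (antiperiplanar to σ*C–O and away from the silyl ether), so both oxiranes end up cis to CH2OBz and the C2–O and C6–O configurations relative to C1 are set in a meso product.

Step 5
Reactants: 7 meso bis-epoxy ketone
Product: 9 (±)-{(1S*,4R*,5S*,6S*)-4-hydroxy-5-[(triethylsilyl)oxy]-7-oxabicyclo[4.1.0]hept-2-en-5-yl}methyl benzoate, via bis-epoxy hydrazone 8 (not isolated)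
Conditions: N2H4·H2O (1.5 equiv), AcOH (cat.), MeOH, −20 to 0 °C
Reagents that add atoms: none
Why: Wharton transposition, in which the epoxy hydrazone fragments with loss of N2 to turn C4=O / C5–C6 oxirane into C4=C5 / C6–OH with retention at C6 while the second oxirane survives as a vinyl oxirane; 7 is meso, so both enantiotopic oxiranes react and 9 is racemic, and the low temperature and small excess of hydrazine spare the benzoate.

Step 6
Reactants: 9 racemic epoxy allylic alcohol
Product: 10 {(1S,4R,5S,6S)-4-hydroxy-5-[(triethylsilyl)oxy]-7-oxabicyclo[4.1.0]hept-2-en-5-yl}methyl benzoate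
Conditions: (R)-benzotetramisole ((R)-2-phenyl-2,3-dihydroimidazo[2,1-b][1,3]benzothiazole, 5 mol %), (i-PrCO)2O (0.6 equiv), i-Pr2NEt, CHCl3, 0 °C, to about 55% conversion, then chromatography
Reagents that add atoms: none
Why: Acylative kinetic resolution of a cyclic secondary allylic alcohol by a chiral isothiourea, in which the (4S)-alcohol is esterified faster and the slow-reacting (4R)-alcohol 10 is recovered in high ee (at most 50% yield), which fixes the absolute configuration of all four centres.

Step 7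
Reactants: 10 resolved epoxy allylic alcohol
Product: 11 {(1S,4R,5R,6S)-4,5-bis[(triethylsilyl)oxy]-7-oxabicyclo[4.1.0]hept-2-en-5-yl}methyl benzoate
Conditions: Et3SiCl, imidazole, DMF, 0 °C to rt
Reagents that add atoms: chlorotriethylsilane, CC[Si](Cl)(CC)CC
Why: Standard silylation of the only free hydroxyl masks C6–OH so that the later acetylation can only occur at C2–OH.

Step 8
Reactants: 11 bis-silylated vinyl oxirane; 2 benzoic acid
Product: 12 {(1R,2S,3R,6R)-3-(benzoyloxy)-2-hydroxy-1,6-bis[(triethylsilyl)oxy]cyclohex-4-en-1-yl}methyl benzoate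
Conditions: PhCO2H (5 equiv), toluene, 60 °C
Reagents that add atoms: none
Why: Acid-mediated SN2 opening of the vinyl oxirane at the allylic carbon C3 with inversion gives C3–OBz trans to C2–OH, because C2 is neopentylic and not allylic, as in the carboxylic acid openings known for the related senepoxide-type epoxides.

Step 9
Reactants: 12 hydroxy dibenzoate
Product: 13 {(1R,2S,3R,6R)-2-(acetyloxy)-3-(benzoyloxy)-1,6-bis[(triethylsilyl)oxy]cyclohex-4-en-1-yl}methyl benzoate
Conditions: Ac2O, 4-(dimethylamino)pyridine (cat.), pyridine, CH2Cl2, 0 °C to rt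
Reagents that add atoms: acetic anhydride, CC(=O)OC(C)=O
Why: Nucleophile-catalysed acylation of the only free hydroxyl (C2–OH) with no change at any stereocentre.

Step 10
Reactants: 13 bis-silyl ether
Product: 14 [(1S,2S,3R,6R)-2-(acetyloxy)-3-(benzoyloxy)-1,6-dihydroxycyclohex-4-en-1-yl]methyl benzoate
Conditions: HF·pyridine, THF, 0 °C to rt
Reagents that add atoms: none
Why: Fluoride-mediated cleavage of both triethylsilyl ethers under mildly acidic conditions, which leaves the three esters in place and avoids base-induced acyl migration.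

**Compound list**

1 | 4-hydroxybenzyl alcohol | OCc1ccc(O)cc1 | starting material
2 | benzoic acid | OC(=O)c1ccccc1 | starting material
3 | 4-hydroxybenzyl benzoate | Oc1ccc(COC(=O)c2ccccc2)cc1 | intermediate
4 | (1-hydroxy-4-oxocyclohexa-2,5-dien-1-yl)methyl benzoate (p-quinol, achiral) | O=C1C=CC(O)(COC(=O)c2ccccc2)C=C1 | intermediate
5 | {4-oxo-1-[(triethylsilyl)oxy]cyclohexa-2,5-dien-1-yl}methyl benzoate (achiral) | O=C1C=CC(O[Si](CC)(CC)CC)(COC(=O)c2ccccc2)C=C1 | intermediate
6 | (±)-{5-oxo-2-[(triethylsilyl)oxy]-7-oxabicyclo[4.1.0]hept-3-en-2-yl}methyl benzoate, oxirane oxygen trans to OSiEt3 (mono-epoxy enone, not isolated; racemic, one enantiomer drawn) | O1[C@H]2[C@@H]1C(=O)C=C[C@@]2(O[Si](CC)(CC)CC)COC(=O)c1ccccc1 | intermediate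
7 | meso-{2-oxo-6-[(triethylsilyl)oxy]-4,8-dioxatricyclo[5.1.0.0^3,5]octan-6-yl}methyl benzoate, both oxirane oxygens cis to each other and to CH2OBz, trans to OSiEt3 | O1[C@H]2[C@@H]1C(=O)[C@H]3O[C@H]3[C@@]2(O[Si](CC)(CC)CC)COC(=O)c1ccccc1 | intermediate
8 | hydrazone of 7 (bis-epoxy hydrazone, meso, not isolated) | O1[C@H]2[C@@H]1C(=NN)[C@H]3O[C@H]3[C@@]2(O[Si](CC)(CC)CC)COC(=O)c1ccccc1 | intermediate
9 | (±)-{(1S*,4R*,5S*,6S*)-4-hydroxy-5-[(triethylsilyl)oxy]-7-oxabicyclo[4.1.0]hept-2-en-5-yl}methyl benzoate (racemic, one enantiomer drawn; OH cis to oxirane and to CH2OBz) | O1[C@H]2[C@@H]1C=C[C@@H](O)[C@@]2(O[Si](CC)(CC)CC)COC(=O)c1ccccc1 | intermediate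
10 | {(1S,4R,5S,6S)-4-hydroxy-5-[(triethylsilyl)oxy]-7-oxabicyclo[4.1.0]hept-2-en-5-yl}methyl benzoate (single enantiomer) | O1[C@H]2[C@@H]1C=C[C@@H](O)[C@@]2(O[Si](CC)(CC)CC)COC(=O)c1ccccc1 | intermediate
11 | {(1S,4R,5R,6S)-4,5-bis[(triethylsilyl)oxy]-7-oxabicyclo[4.1.0]hept-2-en-5-yl}methyl benzoate | O1[C@H]2[C@@H]1C=C[C@@H](O[Si](CC)(CC)CC)[C@@]2(O[Si](CC)(CC)CC)COC(=O)c1ccccc1 | intermediate
12 | {(1R,2S,3R,6R)-3-(benzoyloxy)-2-hydroxy-1,6-bis[(triethylsilyl)oxy]cyclohex-4-en-1-yl}methyl benzoate | O[C@H]1[C@H](OC(=O)c2ccccc2)C=C[C@@H](O[Si](CC)(CC)CC)[C@@]1(O[Si](CC)(CC)CC)COC(=O)c1ccccc1 | intermediate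
13 | {(1R,2S,3R,6R)-2-(acetyloxy)-3-(benzoyloxy)-1,6-bis[(triethylsilyl)oxy]cyclohex-4-en-1-yl}methyl benzoate | CC(=O)O[C@H]1[C@H](OC(=O)c2ccccc2)C=C[C@@H](O[Si](CC)(CC)CC)[C@@]1(O[Si](CC)(CC)CC)COC(=O)c1ccccc1 | intermediate
14 | [(1S,2S,3R,6R)-2-(acetyloxy)-3-(benzoyloxy)-1,6-dihydroxycyclohex-4-en-1-yl]methyl benzoate | CC(=O)O[C@H]1[C@H](OC(=O)c2ccccc2)C=C[C@@H](O)[C@@]1(O)COC(=O)c1ccccc1 | target

**Step count and risks**

Total steps: 10. Longest linear sequence: 10 (fully linear from 1).

The three steps most likely to fail are steps 4, 6 and 8.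

Step 4 (face selectivity of the double epoxidation). If epoxidation of 5 is unselective or goes syn to the silyl ether, facial control is handed to a hydroxyl group. The fallback sets out from 5. Luche reduction (NaBH4, CeCl3·7H2O, MeOH, −78 °C) gives the dienol with C4–OH cis to CH2OBz, cis-{4-hydroxy-1-[(triethylsilyl)oxy]cyclohexa-2,5-dien-1-yl}methyl benzoate F1, separated from its epimer. m-CPBA (CH2Cl2, 0 °C) then epoxidises both alkenes syn to the allylic hydroxyl (Henbest direction) to give the bis-epoxy alcohol {2-hydroxy-6-[(triethylsilyl)oxy]-4,8-dioxatricyclo[5.1.0.0^3,5]octan-6-yl}methyl benzoate F2. Dess–Martin periodinane oxidation brings the sequence back to the route at 7.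

Step 6 (selectivity factor on a carbinol next to a quaternary centre). If the acylative resolution is unselective, an enzyme that acylates the other enantiomer is used. The fallback sets out from 9. Candida antarctica lipase B with vinyl chloroacetate (t-BuOMe, 30 °C) acylates the (4R)-alcohol (Kazlauskas preference: large quaternary side against the flat vinyl side) to give (1S,4R,5S,6S)-5-[(benzoyloxy)methyl]-5-[(triethylsilyl)oxy]-7-oxabicyclo[4.1.0]hept-2-en-4-yl chloroacetate F3, which is separated from the unreacted (4S)-alcohol. Thiourea/NaHCO3 (EtOH, 50 °C) removes the chloroacetyl group without touching the benzoate or silyl ether, and the sequence comes back to the route at 10.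

Step 8 (regio- and stereoselective acidolysis of the vinyl oxirane). If benzoic acid does not open 11 cleanly at C3 (silyl loss, 1,4-addition), the oxygen is introduced as water and the benzoyl group afterwards. The fallback sets out from 11. Hydrolysis of the vinyl oxirane in (CF3)2CHOH/H2O at rt gives the trans-diol {(1R,2S,3R,6R)-2,3-dihydroxy-1,6-bis[(triethylsilyl)oxy]cyclohex-4-en-1-yl}methyl benzoate F4. Low-temperature benzoylation (BzCl, 2,4,6-collidine, CH2Cl2, −40 °C) acylates the less hindered allylic C3–OH, and the sequence comes back to the route at 12.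

**Further compounds**

F1 | step 4 | cis-{4-hydroxy-1-[(triethylsilyl)oxy]cyclohexa-2,5-dien-1-yl}methyl benzoate (C4–OH cis to CH2OBz) | O[C@H]1C=C[C@@](O[Si](CC)(CC)CC)(COC(=O)c2ccccc2)C=C1
F2 | step 4 | {2-hydroxy-6-[(triethylsilyl)oxy]-4,8-dioxatricyclo[5.1.0.0^3,5]octan-6-yl}methyl benzoate (OH and both oxiranes cis to CH2OBz, meso) | O1[C@H]2[C@@H]1[C@@H](O)[C@H]3O[C@H]3[C@@]2(O[Si](CC)(CC)CC)COC(=O)c1ccccc1
F3 | step 6 | (1S,4R,5S,6S)-5-[(benzoyloxy)methyl]-5-[(triethylsilyl)oxy]-7-oxabicyclo[4.1.0]hept-2-en-4-yl chloroacetate | O1[C@H]2[C@@H]1C=C[C@@H](OC(=O)CCl)[C@@]2(O[Si](CC)(CC)CC)COC(=O)c1ccccc1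
F4 | step 8 | {(1R,2S,3R,6R)-2,3-dihydroxy-1,6-bis[(triethylsilyl)oxy]cyclohex-4-en-1-yl}methyl benzoate | O[C@H]1[C@H](O)C=C[C@@H](O[Si](CC)(CC)CC)[C@@]1(O[Si](CC)(CC)CC)COC(=O)c1ccccc1
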